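**Plan**

1. The retrosynthesis cuts C4–C4a (the aryl–acyl bond of ring C) first, then the O1–C2 aryl ether, then C2–C3 of the ring-B fragment; in the side chain it cuts the aryl–CH2 bond, the bond to the prenyl group and the isopropenyl carbons.
2. Forward: phloroglucinol becomes ring A carrying the finished lavandulyl chain, with only the hydroxyl para to the chain free. An (R)-β-hydroxy ester holding ring B and C2–C4 is joined to it through O1 (Mitsunobu). The ester becomes an S-ethyl thioester, all phenols are freed, and ring C is closed last at C4–C4a.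
3. Enabling feature: ring A is a phloroglucinol ring symmetric about its C6–C8a axis. C4a and C8, the two carbons ortho to O1, each lie between O1 and a free hydroxyl, so a C4 thioester tethered through O1–C2–C3 gives the same 6-substituted flavanone from either carbon.
4. Event: an enzymatic Friedel–Crafts C-acylation (phloroglucinol C-acyltransferase of Pseudomonas protegens) at pH 7.5 on the unprotected triphenol. It needs no acid near the lavandulyl alkenes or the benzylic aryl ether and no base near C2, and leaves no protecting group on the flavanone. The thioester is the only helper and leaves as ethanethiol in the event itself.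
5. Stereochemistry: the side-chain centre comes from an Evans alkylation ((4S)-benzyloxazolidinone, prenyl bromide). C2 comes from Noyori asymmetric transfer hydrogenation to the (R)-carbinol followed by Mitsunobu inversion. The ring closure creates no stereocentre.

Key step: step 16

Assumption: the side-chain centre is (S) by the CIP rules as read from the SMILES (spatially that of (R)-lavandulol), and a recombinant preparation of the acyltransferase, wild type or with a widened acyl pocket, is taken to be at hand.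
Abbreviations: MOM = methoxymethyl; TIPS = tri(propan-2-yl)silyl; Piv = 2,2-dimethylpropanoyl; (2S)-lavandulyl = (2S)-5-methyl-2-(prop-1-en-2-yl)hex-4-en-1-yl.

**Route**

Step 1
Reactants: 1 phloroglucinol (benzene-1,3,5-triol)
Product: 2 3,5-bis(methoxymethoxy)phenol
Conditions: MOMCl (2.0 equiv), i-Pr2NEt, DMF, 0 °C to rt; chromatography
Reagents that add atoms: chloromethyl methyl ether (MOMCl), COCCl
Why: O-alkylation of the phenoxide (Williamson type) with two equivalents should give the bis-ether as the main part of a statistical mixture, separable from the mono- and tris-ethers, and its free hydroxyl is the one that will lie para to the side chain.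

Step 2
Reactants: 2 3,5-bis(methoxymethoxy)phenol
Product: 3 [3,5-bis(methoxymethoxy)phenoxy]tri(propan-2-yl)silane
Conditions: i-Pr3SiCl, imidazole, DMF, rt
Reagents that add atoms: chlorotri(propan-2-yl)silane (TIPSCl), CC(C)[Si](Cl)(C(C)C)C(C)C
Why: Silyl ether formation puts a bulky, non-coordinating group on the third oxygen, so that the next lithiation should go between the two MOM ethers.

Step 3
Reactants: 3 [3,5-bis(methoxymethoxy)phenoxy]tri(propan-2-yl)silane; 4 (4S)-4-benzyl-3-(prop-2-enoyl)-1,3-oxazolidin-2-one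
Product: 8 (4S)-4-benzyl-3-{3-[2,6-bis(methoxymethoxy)-4-(TIPS-oxy)phenyl]propanoyl}-1,3-oxazolidin-2-one, via aryllithium 5 (not isolated), via arylmagnesium bromide 6 (not isolated), via magnesium enolate 7 (not isolated)
Conditions: n-BuLi, THF, 0 °C; MgBr2·OEt2, 0 °C; CuBr·SMe2 (20 mol%), then 4, −40 to 0 °C; aq NH4Cl
Reagents that add atoms: none
Why: Directed ortho-metalation at the carbon flanked by both MOM ethers, transmetalation to the Grignard reagent and copper-catalysed conjugate addition to the acryloyl imide should attach the three-carbon acyl chain already bound to the auxiliary; no stereocentre is formed.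

Step 4
Reactants: 8 (4S)-4-benzyl-3-{3-[2,6-bis(methoxymethoxy)-4-(TIPS-oxy)phenyl]propanoyl}-1,3-oxazolidin-2-one
Product: 10 (4S)-4-benzyl-3-[(2S)-2-{[2,6-bis(methoxymethoxy)-4-(TIPS-oxy)phenyl]methyl}-5-methylhex-4-enoyl]-1,3-oxazolidin-2-one, via sodium enolate 9 (not isolated)
Conditions: NaN(SiMe3)2, THF, −78 °C; prenyl bromide, −78 to −40 °C
Reagents that add atoms: 1-bromo-3-methylbut-2-ene (prenyl bromide), CC(C)=CCBr
Why: Evans alkylation, in which the chelated sodium (Z)-enolate should be attacked by prenyl bromide on the face opposite the benzyl group of the (4S)-auxiliary, setting the (S) centre of the future lavandulyl chain.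

Step 5
Reactants: 10 (4S)-4-benzyl-3-[(2S)-2-{[2,6-bis(methoxymethoxy)-4-(TIPS-oxy)phenyl]methyl}-5-methylhex-4-enoyl]-1,3-oxazolidin-2-one
Product: 12 (2S)-2-{[2,6-bis(methoxymethoxy)-4-(TIPS-oxy)phenyl]methyl}-5-methylhex-4-enoic acid, via peroxy acid 11 (not isolated)
Conditions: LiOH, H2O2, THF/H2O, 0 °C; Na2SO3; cold HCl to pH 4
Reagents that add atoms: hydrogen peroxide (as LiOOH), OO
Why: Hydroperoxide cleavage of the Evans imide at the exocyclic carbonyl followed by sulfite reduction of the peroxy acid should free the acid and the auxiliary without touching the α-centre.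

Step 6
Reactants: 12 (2S)-2-{[2,6-bis(methoxymethoxy)-4-(TIPS-oxy)phenyl]methyl}-5-methylhex-4-enoic acid
Product: 14 (3S)-3-{[2,6-bis(methoxymethoxy)-4-(TIPS-oxy)phenyl]methyl}-6-methylhept-5-en-2-one, via dilithium diolate 13 (not isolated)
Conditions: MeLi (3 equiv), THF, −78 to 0 °C; aq NH4Cl
Reagents that add atoms: methyllithium, [Li]C
Why: Addition of methyllithium to the lithium carboxylate should stop at the dilithium gem-diolate, which gives the methyl ketone on hydrolysis (ketone synthesis from a carboxylic acid) without enolising the α-centre.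

Step 7
Reactants: 14 (3S)-3-{[2,6-bis(methoxymethoxy)-4-(TIPS-oxy)phenyl]methyl}-6-methylhept-5-en-2-one
Product: 15 {3,5-bis(methoxymethoxy)-4-[(2S)-lavandulyl]phenoxy}tri(propan-2-yl)silane
Conditions: Cp2TiMe2, toluene/THF, 65 °C, dark
Reagents that add atoms: dimethyltitanocene (Cp2TiMe2), C[Ti](C)(C1C=CC=C1)C1C=CC=C1
Why: Petasis methylenation through a non-basic titanium methylidene should turn the enolisable α-branched ketone into the isopropenyl group without epimerisation, completing the lavandulyl chain.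

Step 8
Reactants: 15 {3,5-bis(methoxymethoxy)-4-[(2S)-lavandulyl]phenoxy}tri(propan-2-yl)silane
Product: 16 3,5-bis(methoxymethoxy)-4-[(2S)-lavandulyl]phenol
Conditions: Bu4NF, THF, 0 °C; aq NH4Cl
Reagents that add atoms: none
Why: Fluoride cleavage of the aryl silyl ether should free only the phenol para to the side chain, the MOM ethers and alkenes being inert.

Step 9
Reactants: 17 4-hydroxy-2-methoxybenzaldehyde
Product: 18 4-formyl-3-methoxyphenyl 2,2-dimethylpropanoate
Conditions: t-BuCOCl, Et3N, DMAP (cat.), CH2Cl2, 0 °C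
Reagents that add atoms: 2,2-dimethylpropanoyl chloride (PivCl), CC(C)(C)C(Cl)=O
Why: Acylation of the phenol gives an electron-withdrawing ester on ring B, which should lower the tendency of the later benzylic carbon to ionise.

Step 10
Reactants: 18 4-formyl-3-methoxyphenyl 2,2-dimethylpropanoate
Product: 19 ethyl 3-[2-methoxy-4-(Piv-oxy)phenyl]-3-oxopropanoate
Conditions: N2CHCO2Et, NbCl5 (5 mol%), CH2Cl2, rt
Reagents that add atoms: ethyl diazoacetate, CCOC(=O)C=[N+]=[N-]
Why: Roskamp reaction, in which Lewis-acid-promoted addition of the diazo ester to the aldehyde and a 1,2-hydride shift with loss of N2 should give the β-keto ester and so form the C2–C3 bond.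

Step 11
Reactants: 19 ethyl 3-[2-methoxy-4-(Piv-oxy)phenyl]-3-oxopropanoate
Product: 20 ethyl (3R)-3-hydroxy-3-[2-methoxy-4-(Piv-oxy)phenyl]propanoate
Conditions: RuCl[(R,R)-TsDPEN](p-cymene) (1 mol%), HCO2H/Et3N (5:2), EtOAc, 30 °C
Reagents that add atoms: none
Why: Noyori asymmetric transfer hydrogenation, in which the (R,R)-TsDPEN ruthenium hydride should deliver hydride to the face of the aryl ketone that gives the (R)-carbinol (the sense established for aryl ketones), leaving both esters untouched.

Step 12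
Reactants: 16 3,5-bis(methoxymethoxy)-4-[(2S)-lavandulyl]phenol; 20 ethyl (3R)-3-hydroxy-3-[2-methoxy-4-(Piv-oxy)phenyl]propanoate
Product: 21 ethyl (3S)-3-{3,5-bis(methoxymethoxy)-4-[(2S)-lavandulyl]phenoxy}-3-[2-methoxy-4-(Piv-oxy)phenyl]propanoate
Conditions: PPh3, DIAD, toluene, 0 °C to rt
Reagents that add atoms: none
Why: Mitsunobu reaction, in which the unhindered phenol should displace the activated benzylic hydroxyl by SN2 with inversion ((R)-alcohol to (S)-aryl ether), setting C2 of the target while the pivalate on ring B disfavours ionisation.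

Step 13
Reactants: 21 ethyl (3S)-3-{3,5-bis(methoxymethoxy)-4-[(2S)-lavandulyl]phenoxy}-3-[2-methoxy-4-(Piv-oxy)phenyl]propanoate
Product: 22 (3S)-3-{3,5-bis(methoxymethoxy)-4-[(2S)-lavandulyl]phenoxy}-3-(4-hydroxy-2-methoxyphenyl)propanoic acid
Conditions: LiOH, THF/H2O, 0 °C; cold HCl to pH 4
Reagents that add atoms: lithium hydroxide, [Li+].[OH-]
Why: Saponification should cleave the ethyl ester and the aryl pivalate in one operation, acyl substitution at 0 °C being expected to outrun β-elimination of the aryloxide.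

Step 14
Reactants: 22 (3S)-3-{3,5-bis(methoxymethoxy)-4-[(2S)-lavandulyl]phenoxy}-3-(4-hydroxy-2-methoxyphenyl)propanoic acid
Product: 23 S-ethyl (3S)-3-{3,5-bis(methoxymethoxy)-4-[(2S)-lavandulyl]phenoxy}-3-(4-hydroxy-2-methoxyphenyl)propanethioate
Conditions: EtSH (5 equiv), EDC·HCl, DMAP (cat.), CH2Cl2, 0 °C
Reagents that add atoms: ethanethiol, CCS
Why: Steglich-type thioesterification, in which the excess thiol is far more nucleophilic than the free phenol, should give selectively the S-ethyl thioester, an acyl donor of the kind the acyltransferase accepts.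

Step 15
Reactants: 23 S-ethyl (3S)-3-{3,5-bis(methoxymethoxy)-4-[(2S)-lavandulyl]phenoxy}-3-(4-hydroxy-2-methoxyphenyl)propanethioate
Product: 25 S-ethyl (3S)-3-{3,5-dihydroxy-4-[(2S)-lavandulyl]phenoxy}-3-(4-hydroxy-2-methoxyphenyl)propanethioate, via tris(trimethylsilyl) ether 24 (not isolated)
Conditions: Me3SiOTf, 2,2'-bipyridyl, CH2Cl2, 0 °C to rt; then H2O
Reagents that add atoms: none
Why: Non-acidic cleavage of aromatic MOM ethers by silyl triflate in the presence of 2,2'-bipyridyl, through aryl trimethylsilyl ethers hydrolysed on adding water, should spare the alkenes, the benzylic aryl ether and the thioester.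

Step 16
Reactants: 25 S-ethyl (3S)-3-{3,5-dihydroxy-4-[(2S)-lavandulyl]phenoxy}-3-(4-hydroxy-2-methoxyphenyl)propanethioate
Product: 26 (2S)-5,7-dihydroxy-2-(4-hydroxy-2-methoxyphenyl)-6-[(2S)-lavandulyl]-2,3-dihydro-4H-chromen-4-one (target)
Conditions: C-acyltransferase (PhlACB of Pseudomonas protegens, cell-free extract, wild type or pocket-widened variant), potassium phosphate buffer (KH2PO4/K2HPO4, 50 mM, pH 7.5), DMSO (10% v/v), 30 °C, argon
Reagents that add atoms: none
Why: Proposed new method: the S-ethyl thioester of 25 is expected to pass its acyl group to the active-site cysteine of the acyltransferase (ethanethiol leaves), and the tethered ring A, bound as a resorcinol-type phenolate, then attacks this enzyme-bound thioester carbonyl through C4a in a Friedel–Crafts C-acylation, after which proton loss restores the aromatic ring. The closest known reaction type is the bimolecular C-acylation of phloroglucinol and resorcinols by this enzyme with thioester or phenyl ester donors (and its Fries-type O-to-C acyl shift), which places the acyl group ortho to one hydroxyl and para to the other, the relation C4a has to the C5 and C7 hydroxyls; new here are the intramolecular course and the bulky β-aryl-β-aryloxy acyl group, for which a variant with a widened acyl pocket may be needed. Ring C closes in a 6-exo-trig mode, the aromatic carbon adding to the exocyclic thioester carbonyl. No stereocentre is formed: C2 and the side-chain centre are carried in, and at pH 7.5 and 30 °C neither E1cB loss of the aryloxide from the thioester nor opening of the flavanone to the chalcone should compete. The step needs C- over O-acylation and a choice between the two carbons ortho to O1: the first should follow from the chemoselectivity of the enzyme and from ring size (acylation at O5 would need an eight-membered lactone), and the second needs no control because C4a and C8 are equivalent, each lying between O1 and a free hydroxyl on a ring A symmetric about its C6–C8a axis. Hydrolysis of the thioester is the competing process, to be held back by the near-neutral pH and a high enzyme loading.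

**Compound list**

1 | phloroglucinol | Oc1cc(O)cc(O)c1 | starting material
2 | 3,5-bis(methoxymethoxy)phenol | COCOc1cc(O)cc(OCOC)c1 | intermediate
3 | [3,5-bis(methoxymethoxy)phenoxy]tri(propan-2-yl)silane | COCOc1cc(OCOC)cc(O[Si](C(C)C)(C(C)C)C(C)C)c1 | intermediate
4 | (4S)-4-benzyl-3-(prop-2-enoyl)-1,3-oxazolidin-2-one | C=CC(=O)N1[C@@H](Cc2ccccc2)COC1=O | starting material
5 | [2,6-bis(methoxymethoxy)-4-(TIPS-oxy)phenyl]lithium | [Li]c1c(OCOC)cc(O[Si](C(C)C)(C(C)C)C(C)C)cc1OCOC | intermediate
6 | [2,6-bis(methoxymethoxy)-4-(TIPS-oxy)phenyl]magnesium bromide | Br[Mg]c1c(OCOC)cc(O[Si](C(C)C)(C(C)C)C(C)C)cc1OCOC | intermediate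
7 | bromomagnesium (Z)-enolate of 8 | Br[Mg]O/C(=C\Cc1c(OCOC)cc(O[Si](C(C)C)(C(C)C)C(C)C)cc1OCOC)N1[C@@H](Cc2ccccc2)COC1=O | intermediate
8 | (4S)-4-benzyl-3-{3-[2,6-bis(methoxymethoxy)-4-(TIPS-oxy)phenyl]propanoyl}-1,3-oxazolidin-2-one | O=C(CCc1c(OCOC)cc(O[Si](C(C)C)(C(C)C)C(C)C)cc1OCOC)N1[C@@H](Cc2ccccc2)COC1=O | intermediate
9 | sodium (Z)-enolate of 8 | [Na+].[O-]/C(=C\Cc1c(OCOC)cc(O[Si](C(C)C)(C(C)C)C(C)C)cc1OCOC)N1[C@@H](Cc2ccccc2)COC1=O | intermediate
10 | (4S)-4-benzyl-3-[(2S)-2-{[2,6-bis(methoxymethoxy)-4-(TIPS-oxy)phenyl]methyl}-5-methylhex-4-enoyl]-1,3-oxazolidin-2-one | O=C([C@@H](CC=C(C)C)Cc1c(OCOC)cc(O[Si](C(C)C)(C(C)C)C(C)C)cc1OCOC)N1[C@@H](Cc2ccccc2)COC1=O | intermediate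
11 | lithium (2S)-2-{[2,6-bis(methoxymethoxy)-4-(TIPS-oxy)phenyl]methyl}-5-methylhex-4-eneperoxoate | [Li+].[O-]OC(=O)[C@@H](CC=C(C)C)Cc1c(OCOC)cc(O[Si](C(C)C)(C(C)C)C(C)C)cc1OCOC | intermediate
12 | (2S)-2-{[2,6-bis(methoxymethoxy)-4-(TIPS-oxy)phenyl]methyl}-5-methylhex-4-enoic acid | OC(=O)[C@@H](CC=C(C)C)Cc1c(OCOC)cc(O[Si](C(C)C)(C(C)C)C(C)C)cc1OCOC | intermediate
13 | dilithium (3S)-3-{[2,6-bis(methoxymethoxy)-4-(TIPS-oxy)phenyl]methyl}-6-methylhept-5-ene-2,2-diolate | [Li+].[Li+].CC([O-])([O-])[C@@H](CC=C(C)C)Cc1c(OCOC)cc(O[Si](C(C)C)(C(C)C)C(C)C)cc1OCOC | intermediate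
14 | (3S)-3-{[2,6-bis(methoxymethoxy)-4-(TIPS-oxy)phenyl]methyl}-6-methylhept-5-en-2-one | CC(=O)[C@@H](CC=C(C)C)Cc1c(OCOC)cc(O[Si](C(C)C)(C(C)C)C(C)C)cc1OCOC | intermediate
15 | {3,5-bis(methoxymethoxy)-4-[(2S)-lavandulyl]phenoxy}tri(propan-2-yl)silane | C=C(C)[C@@H](CC=C(C)C)Cc1c(OCOC)cc(O[Si](C(C)C)(C(C)C)C(C)C)cc1OCOC | intermediate
16 | 3,5-bis(methoxymethoxy)-4-[(2S)-lavandulyl]phenol | C=C(C)[C@@H](CC=C(C)C)Cc1c(OCOC)cc(O)cc1OCOC | intermediate
17 | 4-hydroxy-2-methoxybenzaldehyde | COc1cc(O)ccc1C=O | starting material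
18 | 4-formyl-3-methoxyphenyl 2,2-dimethylpropanoate | COc1cc(OC(=O)C(C)(C)C)ccc1C=O | intermediate
19 | ethyl 3-[2-methoxy-4-(Piv-oxy)phenyl]-3-oxopropanoate | CCOC(=O)CC(=O)c1ccc(OC(=O)C(C)(C)C)cc1OC | intermediate
20 | ethyl (3R)-3-hydroxy-3-[2-methoxy-4-(Piv-oxy)phenyl]propanoate | CCOC(=O)C[C@@H](O)c1ccc(OC(=O)C(C)(C)C)cc1OC | intermediate
21 | ethyl (3S)-3-{3,5-bis(methoxymethoxy)-4-[(2S)-lavandulyl]phenoxy}-3-[2-methoxy-4-(Piv-oxy)phenyl]propanoate | C=C(C)[C@@H](CC=C(C)C)Cc1c(OCOC)cc(O[C@@H](CC(=O)OCC)c2ccc(OC(=O)C(C)(C)C)cc2OC)cc1OCOC | intermediate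
22 | (3S)-3-{3,5-bis(methoxymethoxy)-4-[(2S)-lavandulyl]phenoxy}-3-(4-hydroxy-2-methoxyphenyl)propanoic acid | C=C(C)[C@@H](CC=C(C)C)Cc1c(OCOC)cc(O[C@@H](CC(=O)O)c2ccc(O)cc2OC)cc1OCOC | intermediate
23 | S-ethyl (3S)-3-{3,5-bis(methoxymethoxy)-4-[(2S)-lavandulyl]phenoxy}-3-(4-hydroxy-2-methoxyphenyl)propanethioate | C=C(C)[C@@H](CC=C(C)C)Cc1c(OCOC)cc(O[C@@H](CC(=O)SCC)c2ccc(O)cc2OC)cc1OCOC | intermediate
24 | tris(trimethylsilyl) ether of 25 | C=C(C)[C@@H](CC=C(C)C)Cc1c(O[Si](C)(C)C)cc(O[C@@H](CC(=O)SCC)c2ccc(O[Si](C)(C)C)cc2OC)cc1O[Si](C)(C)C | intermediate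
25 | S-ethyl (3S)-3-{3,5-dihydroxy-4-[(2S)-lavandulyl]phenoxy}-3-(4-hydroxy-2-methoxyphenyl)propanethioate | C=C(C)[C@@H](CC=C(C)C)Cc1c(O)cc(O[C@@H](CC(=O)SCC)c2ccc(O)cc2OC)cc1O | intermediate
26 | (2S)-5,7-dihydroxy-2-(4-hydroxy-2-methoxyphenyl)-6-[(2S)-5-methyl-2-(prop-1-en-2-yl)hex-4-en-1-yl]-2,3-dihydro-4H-chromen-4-one | C=C(C)[C@@H](CC=C(C)C)Cc1c(O)cc2c(c1O)C(=O)C[C@@H](c1ccc(O)cc1OC)O2 | target

**Count and risks**

Total step count: 16. Longest linear sequence: 13 steps (steps 1–8, then 12–16).

Step 16 is the most likely to fail. The bulky substrate may not bind productively or may not acylate the active-site cysteine, so that slow hydrolysis of the thioester takes over. The fallback uses known chemistry and sets out from acid 22. Trifluoroacetic anhydride with 2,6-di-tert-butyl-4-methylpyridine in CH2Cl2 at −20 to 0 °C should convert 22 into the bis(trifluoroacetyl) mixed anhydride F1, the free phenol of ring B being acylated as well. F1 should close by intramolecular Friedel–Crafts acylation onto the trioxygenated ring A, as known for 3-aryloxypropanoic acids going to chroman-4-ones, to give the flavanone trifluoroacetate F2; the same symmetry makes the site of attack immaterial. Aqueous NaHCO3 work-up should cleave the aryl trifluoroacetate to the bis-MOM flavanone F3. Me3SiOTf/2,2'-bipyridyl followed by water, as in step 15, then removes the two MOM ethers, and the fallback comes back to the route at 26.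

Step 12 is next. The activated β-hydroxy ester may dehydrate to the cinnamate instead of being displaced, and partial ionisation at the benzylic carbon would erode the configuration at C2. The fallback forms the ether at the alcohol oxidation level, where no acidic hydrogen lies next to the reacting carbon, and sets out from 20 and 16. LiBH4 in THF at 0 °C should reduce the ethyl ester of 20 to the diol F4, the hindered aryl pivalate being expected to survive. TBSCl and imidazole in CH2Cl2 at −20 °C silylate the primary hydroxyl to give the silyl ether F5. Mitsunobu reaction of F5 with 16 (PPh3, DIAD, toluene) gives the inverted aryl ether F6. HF·pyridine in THF frees the primary alcohol F7, and TEMPO with PhI(OAc)2 in MeCN/H2O oxidises it to the pivalate acid F8. LiOH in THF/H2O removes the pivalate, and the fallback comes back to the route at 22.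

Step 3 is third. Transfer of the doubly ortho-substituted aryl group may be sluggish, and the acryloyl imide may polymerise or suffer 1,2-addition. The fallback builds the chain by olefination instead of conjugate addition and sets out from 3. Aryllithium 5, made as in step 3, is quenched with DMF to give the aldehyde F9. Horner–Wadsworth–Emmons reaction of F9 with diethyl {2-[(4S)-4-benzyl-2-oxo-1,3-oxazolidin-3-yl]-2-oxoethyl}phosphonate (LiCl, i-Pr2NEt, MeCN) gives the (E)-cinnamoyl imide F10. Hydrogenation of F10 (H2, Pd/C, EtOAc) saturates the alkene, and the fallback comes back to the route at 8.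

**Further compounds**

F1 | step 16 | (3S)-3-{3,5-bis(methoxymethoxy)-4-[(2S)-lavandulyl]phenoxy}-3-[2-methoxy-4-(trifluoroacetoxy)phenyl]propanoic trifluoroacetic anhydride | C=C(C)[C@@H](CC=C(C)C)Cc1c(OCOC)cc(O[C@@H](CC(=O)OC(=O)C(F)(F)F)c2ccc(OC(=O)C(F)(F)F)cc2OC)cc1OCOC
F2 | step 16 | 4-{(2S)-5,7-bis(methoxymethoxy)-6-[(2S)-lavandulyl]-4-oxo-3,4-dihydro-2H-chromen-2-yl}-3-methoxyphenyl trifluoroacetate | C=C(C)[C@@H](CC=C(C)C)Cc1c(OCOC)cc2c(c1OCOC)C(=O)C[C@@H](c1ccc(OC(=O)C(F)(F)F)cc1OC)O2
F3 | step 16 | (2S)-2-(4-hydroxy-2-methoxyphenyl)-5,7-bis(methoxymethoxy)-6-[(2S)-lavandulyl]-2,3-dihydro-4H-chromen-4-one | C=C(C)[C@@H](CC=C(C)C)Cc1c(OCOC)cc2c(c1OCOC)C(=O)C[C@@H](c1ccc(O)cc1OC)O2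
F4 | step 12 | 4-[(1R)-1,3-dihydroxypropyl]-3-methoxyphenyl 2,2-dimethylpropanoate | OCC[C@@H](O)c1ccc(OC(=O)C(C)(C)C)cc1OC
F5 | step 12 | 4-[(1R)-3-{[tert-butyl(dimethyl)silyl]oxy}-1-hydroxypropyl]-3-methoxyphenyl 2,2-dimethylpropanoate | CC(C)(C)[Si](C)(C)OCC[C@@H](O)c1ccc(OC(=O)C(C)(C)C)cc1OC
F6 | step 12 | 4-[(1S)-1-{3,5-bis(methoxymethoxy)-4-[(2S)-lavandulyl]phenoxy}-3-{[tert-butyl(dimethyl)silyl]oxy}propyl]-3-methoxyphenyl 2,2-dimethylpropanoate | C=C(C)[C@@H](CC=C(C)C)Cc1c(OCOC)cc(O[C@@H](CCO[Si](C)(C)C(C)(C)C)c2ccc(OC(=O)C(C)(C)C)cc2OC)cc1OCOC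
F7 | step 12 | 4-[(1S)-1-{3,5-bis(methoxymethoxy)-4-[(2S)-lavandulyl]phenoxy}-3-hydroxypropyl]-3-methoxyphenyl 2,2-dimethylpropanoate | C=C(C)[C@@H](CC=C(C)C)Cc1c(OCOC)cc(O[C@@H](CCO)c2ccc(OC(=O)C(C)(C)C)cc2OC)cc1OCOC
F8 | step 12 | (3S)-3-{3,5-bis(methoxymethoxy)-4-[(2S)-lavandulyl]phenoxy}-3-[2-methoxy-4-(Piv-oxy)phenyl]propanoic acid | C=C(C)[C@@H](CC=C(C)C)Cc1c(OCOC)cc(O[C@@H](CC(=O)O)c2ccc(OC(=O)C(C)(C)C)cc2OC)cc1OCOC
F9 | step 3 | 2,6-bis(methoxymethoxy)-4-(TIPS-oxy)benzaldehyde | O=Cc1c(OCOC)cc(O[Si](C(C)C)(C(C)C)C(C)C)cc1OCOC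
F10 | step 3 | (4S)-4-benzyl-3-{(2E)-3-[2,6-bis(methoxymethoxy)-4-(TIPS-oxy)phenyl]prop-2-enoyl}-1,3-oxazolidin-2-one | O=C(/C=C/c1c(OCOC)cc(O[Si](C(C)C)(C(C)C)C(C)C)cc1OCOC)N1[C@@H](Cc2ccccc2)COC1=O
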